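The readings are calculated for an exercise; noise was put on by code.

1. The dusk run held 8.64 times the initiator of the summer run and had 2.48 times its product at 20.0 h. The logarithm of the second ratio over that of the first is 0.422. Call this the initiator exponent, the apparent order of product in initiator at a fixed time. At 6.00 h the same ratio reads 0.559, higher, so between these two readings it falls.

in all of them: substrate 0.10 M; radical scavenger 0.20 mM

| run | coupling partner | scavenger | initiator | remark | time |
|---|---|---|---|---|---|
| summer | 0.13 M | 0.080 M | 0.88 mM | run made earlier |  |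
| dusk | 0.13 M | 0.080 M | 7.6 mM | run made earlier |  |
| gamma | 0.130 M | 0.0800 M | 6.0 mM |  | 30 h |
| eta | 0.130 M | 0.0800 M | 2.0 mM |  | 30 h |
| epsilon | 0.130 M | 0.0800 M | 1.0 mM |  | 30 h |
| alpha | 0.130 M | 0.0800 M | 1.4 mM |  | 30 h |
| theta | 0.130 M | 0.0800 M | 0.80 mM |  | 30 h |
| delta | 0.130 M | 0.0800 M | 4.0 mM |  | 30 h |

- summer (time / h: product / %, substrate / %): 3.00: 4.2, 92.5; 6.00: 9.8, 83.6; 10.0: 16.0, 76.5; 12.0: 17.9, 74.3; 15.0: 20.6, 71.1; 20.0: 24.5, 68.5
- dusk (time / h: product / %, substrate / %): 1.50: 10.9, 81.1; 2.50: 16.2, 71.7; 4.00: 24.4, 61.3; 6.00: 32.7, 51.8; 10.0: 45.0, 41.9; 15.0: 55.1, 34.8; 20.0: 60.8, 30.9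

(scatter of a reading: 0.3 percentage points)

- a reading of substrate is of its free form alone

1. the flasks by amount of product, in percent of the substrate charged, highest first, at 30 h (gamma / eta / epsilon / alpha / theta / delta)
2. the amount of product, in percent of the substrate charged of the flask you put first, at 30 h
3. the amount of product, in percent of the substrate charged of the flask you put last, at 30 h

2. You take over flasks that differ in initiator. Rank them by it: gamma has the most, 6.0 mM, and theta the least, 0.80 mM. Leave the other charges alone, since the exponent was read with them held.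

3. Don't read lost substrate as product: at 20.0 h dusk shows 30.9% substrate and 60.8% product, so 8.3 percentage points stand in neither.

4. To reach 30 h, I let each run's last gain shrink twice more by its own last factor, 0.848 for summer and 0.564 for dusk. That gives summer 30.6% and dusk 65.8%. The exponent, read at 20.0 h and taken over unchanged to 30 h, then carries dusk to gamma, 59.6%, and summer to theta, 29.4%.

5. The forecast says gamma > delta > eta > alpha > epsilon > theta, with 62% and 28%, above my top and below my low: “The ordering follows initiator.”

6. The flasks give gamma > delta > eta > alpha > epsilon > theta: gamma 64.1%, theta 28.8%, with initiator at 5.7% of its charge in gamma and 5.7% in theta.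

    initiator → 2 initiating radical (k = 2.66 × 10⁻⁵ s⁻¹)
    substrate + initiating radical → capped initiator + first chain carrier (k = 7250 M⁻¹ s⁻¹)
    coupling partner + first chain carrier → product + second chain carrier (k = 131 M⁻¹ s⁻¹)
    substrate + second chain carrier → released group + first chain carrier (k = 67.1 M⁻¹ s⁻¹)
    2 first chain carrier → ended chains A (k = 1.00 × 10⁶ M⁻¹ s⁻¹)
    2 second chain carrier → ended chains B (k = 2.00 × 10⁶ M⁻¹ s⁻¹)
    first chain carrier + radical scavenger → ended chains C (k = 1.20 × 10⁷ M⁻¹ s⁻¹)
    substrate + released group ⇌ idle adduct, settled at all times (K = 978 M⁻¹)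
    scavenger + released group → scavenged by-product (k = 0.0412 M⁻¹ s⁻¹)

7. Between gamma and theta the exponent reads 0.397 at 30 h. Carried from theta with 0.422, the earlier runs' exponent gives 42.4% for eta at 2.0 mM of initiator, and eta stands at 43.2%.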